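**Retrosynthetic overview**
- Target 13 comes from its TBS ether 12 by Si–O cleavage. The only ring built is the 2,2-dimethyl-2H-pyran (O1–C2–C3–C4, fused at C4a–C8a), closed on the complete side chain by a thermal propargyl-ether Claisen / 1,5-H shift / oxa-6π cascade of 8 that forms C4a–C4 and O1–C2.
- Feature used: O1 sits on C8a para to the C6 acyl group and C4 sits on C4a next to the hydrogen-bonded C5–OH. A 1,1-dimethylpropargyl ether on the para oxygen gives exactly this pattern when the OH···O=C chelate directs the shift.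
- 8 comes from 7 by silylation, and 7 from diketone 6 by Ru–TsDPEN transfer hydrogenation of the benzoyl carbonyl, which sets the single (S) stereocentre.
- 6 comes from aryl benzoate 5 by Baker–Venkataraman acyl shift, chosen over a strong-base crossed Claisen so that the terminal alkyne is never exposed to an amide base; 5 comes from 3, and 3 from 1 + 2 by selective 4′-O-alkylation.
- Ring order: both benzene rings are bought; the pyran is closed in step 6.

Key step: step 6

Assumption: the carbinol centre of the given SMILES is (S) (O > Ph > CH2 > H). Primed locants refer to the acylphenyl ring of open-chain compounds (C1′ bears the acyl group); unprimed ring locants refer to the chromene.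

**Step 1**
Reactants: 1 2′,4′-dihydroxy-6′-methoxyacetophenone; 2 3-chloro-3-methylbut-1-yne
Product: 3 1-[2-hydroxy-6-methoxy-4-(2-methylbut-3-yn-2-yloxy)phenyl]ethan-1-one
Conditions: 2 (1.5 equiv), K2CO3 (2 equiv), KI (0.2 equiv), CuI (5 mol %), acetone, 55 °C
Reagents that add atoms: none
Why: Cu(I)-assisted O-alkylation of a phenoxide with a tertiary propargylic chloride; C4′–OH is the more acidic, unchelated hydroxyl while C2′–OH is held in the hydrogen bond to the ketone, so mono-etherification para to the acetyl group is expected.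

**Step 2**
Reactants: 3 1-[2-hydroxy-6-methoxy-4-(2-methylbut-3-yn-2-yloxy)phenyl]ethan-1-one; 4 benzoyl chloride
Product: 5 2-acetyl-3-methoxy-5-(2-methylbut-3-yn-2-yloxy)phenyl benzoate
Conditions: BzCl (1.3 equiv), pyridine, DMAP (cat.), 0 °C → rt
Reagents that add atoms: none
Why: DMAP-catalysed O-acylation of the remaining phenol with an acid chloride places the benzoyl group on the oxygen next to the acetyl group, as the acyl transfer of step 3 requires.

**Step 3**
Reactants: 5 2-acetyl-3-methoxy-5-(2-methylbut-3-yn-2-yloxy)phenyl benzoate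
Product: 6 1-[2-hydroxy-6-methoxy-4-(2-methylbut-3-yn-2-yloxy)phenyl]-3-phenylpropane-1,3-dione
Conditions: powdered KOH (3 equiv), pyridine, 50 °C; then cold 10% aq. AcOH to pH 5
Reagents that add atoms: none
Why: Baker–Venkataraman rearrangement, in which the methyl ketone enolate attacks the neighbouring benzoate through a six-membered transition state and the stabilised diketone enolate drives the O→C acyl shift; hydroxide does not touch the alkyne or the aryl ether, and the mild acid quench avoids cyclodehydration to a flavone.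

**Step 4**
Reactants: 6 1-[2-hydroxy-6-methoxy-4-(2-methylbut-3-yn-2-yloxy)phenyl]-3-phenylpropane-1,3-dione
Product: 7 (S)-3-hydroxy-1-[2-hydroxy-6-methoxy-4-(2-methylbut-3-yn-2-yloxy)phenyl]-3-phenylpropan-1-one
Conditions: RuCl[(S,S)-TsDPEN](p-cymene) (2 mol %), HCO2H/Et3N (5:2), CH2Cl2, 25–30 °C, stopped at mono-reduction
Reagents that add atoms: none
Why: Noyori–Ikariya asymmetric transfer hydrogenation of a 1,3-diketone to a β-hydroxy ketone; only the benzoyl carbonyl should react, because the other ketone is di-ortho-substituted, conjugated to a trioxygenated ring and hydrogen-bonded, and the (S,S)-catalyst should deliver hydride to the face that gives the (S)-benzylic alcohol, as it does for aryl alkyl ketones (CH/π contact between the phenyl ring and the η6-arene).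

**Step 5**
Reactants: 7 (S)-3-hydroxy-1-[2-hydroxy-6-methoxy-4-(2-methylbut-3-yn-2-yloxy)phenyl]-3-phenylpropan-1-one
Product: 8 (S)-3-[(tert-butyldimethylsilyl)oxy]-1-[2-hydroxy-6-methoxy-4-(2-methylbut-3-yn-2-yloxy)phenyl]-3-phenylpropan-1-one
Conditions: TBSCl (1.3 equiv), imidazole (2.5 equiv), DMF, 0 °C → rt
Reagents that add atoms: tert-butyldimethylsilyl chloride, CC(C)(C)[Si](C)(C)Cl
Why: Imidazole-mediated silylation of the secondary alcohol; the chelated, flanked phenol is a poor nucleophile, and any aryl silyl ether formed next to the carbonyl should hydrolyse on aqueous work-up.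

**Step 6**
Reactants: 8 (S)-3-[(tert-butyldimethylsilyl)oxy]-1-[2-hydroxy-6-methoxy-4-(2-methylbut-3-yn-2-yloxy)phenyl]-3-phenylpropan-1-one
Product: 12 (S)-3-[(tert-butyldimethylsilyl)oxy]-1-(5-hydroxy-7-methoxy-2,2-dimethyl-2H-chromen-6-yl)-3-phenylpropan-1-one, via allenyl dienone 9 (not isolated), via ortho-allenyl phenol 10 (not isolated), via ortho-quinone methide 11 (not isolated)
Conditions: degassed o-xylene (0.05 M), 140 °C, Ar, sealed base-washed tube
Reagents that add atoms: none
Why: The aryl 1,1-dimethylpropargyl ether undergoes an aromatic propargyl Claisen ([3,3]) shift that forms C4a–C4 and gives allenyl dienone 9, which tautomerises to ortho-allenyl phenol 10; a 1,5-hydrogen shift from the new C4′–OH to the central allene carbon then gives the (Z)-ortho-quinone methide 11. Thermal disrotatory oxa-6π electrocyclisation of the 1-oxatriene in 11 (O=C–C=CH–CH=CMe2) forms O1–C2 and closes the six-membered pyran with rearomatisation. The closest known reaction type is the thermal rearrangement of aryl 1,1-dimethylpropargyl ethers to 2,2-dimethyl-2H-chromenes, which the gem-dimethyl group accelerates. No stereocentre is created, and the silyl-protected carbinol centre is a spectator under neutral heating free of acid and base. The step needs migration to C3′ (the ring CH flanked by C2′–OH and C4′–O) and not to C5′ (flanked by C4′–O and C6′–OMe); the hydrogen bond of C2′–OH to the ketone favours the ring bond pattern with C3′=C4′ double-bond character, which is the bond the [3,3] shift uses. The same hydrogen bond keeps the C2′ oxygen out of the hydrogen shift, so the ring closes on the former ether oxygen, and the absence of base avoids the competing 5-exo closure to a 2-methylbenzofuran.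

**Step 7**
Reactants: 12 (S)-3-[(tert-butyldimethylsilyl)oxy]-1-(5-hydroxy-7-methoxy-2,2-dimethyl-2H-chromen-6-yl)-3-phenylpropan-1-one
Product: 13 (S)-3-hydroxy-1-(5-hydroxy-7-methoxy-2,2-dimethyl-2H-chromen-6-yl)-3-phenylpropan-1-one
Conditions: HF·pyridine, pyridine, THF, 0 °C → rt
Reagents that add atoms: none
Why: Fluoride-mediated cleavage of the silyl ether in a pyridine-buffered medium, which should leave the β-hydroxy ketone free of E1cB elimination or retro-aldol cleavage and should not protonate the chromene double bond.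

**Compound list**
1 | 1-(2,4-dihydroxy-6-methoxyphenyl)ethan-1-one (2′,4′-dihydroxy-6′-methoxyacetophenone) | CC(=O)c1c(O)cc(O)cc1OC | starting material
2 | 3-chloro-3-methylbut-1-yne | CC(C)(Cl)C#C | starting material
3 | 1-[2-hydroxy-6-methoxy-4-(2-methylbut-3-yn-2-yloxy)phenyl]ethan-1-one | CC(=O)c1c(O)cc(OC(C)(C)C#C)cc1OC | intermediate
4 | benzoyl chloride | O=C(Cl)c1ccccc1 | starting material
5 | 2-acetyl-3-methoxy-5-(2-methylbut-3-yn-2-yloxy)phenyl benzoate | CC(=O)c1c(OC(=O)c2ccccc2)cc(OC(C)(C)C#C)cc1OC | intermediate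
6 | 1-[2-hydroxy-6-methoxy-4-(2-methylbut-3-yn-2-yloxy)phenyl]-3-phenylpropane-1,3-dione (drawn as the diketone tautomer) | COc1cc(OC(C)(C)C#C)cc(O)c1C(=O)CC(=O)c1ccccc1 | intermediate
7 | (S)-3-hydroxy-1-[2-hydroxy-6-methoxy-4-(2-methylbut-3-yn-2-yloxy)phenyl]-3-phenylpropan-1-one | COc1cc(OC(C)(C)C#C)cc(O)c1C(=O)C[C@H](O)c1ccccc1 | intermediate
8 | (S)-3-[(tert-butyldimethylsilyl)oxy]-1-[2-hydroxy-6-methoxy-4-(2-methylbut-3-yn-2-yloxy)phenyl]-3-phenylpropan-1-one | COc1cc(OC(C)(C)C#C)cc(O)c1C(=O)C[C@H](O[Si](C)(C)C(C)(C)C)c1ccccc1 | intermediate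
9 | (3S)-3-[(tert-butyldimethylsilyl)oxy]-1-[2-hydroxy-6-methoxy-3-(3-methylbuta-1,2-dien-1-yl)-4-oxocyclohexa-1,5-dien-1-yl]-3-phenylpropan-1-one (allenyl dienone, ring sp3 centre unassigned) | COC1=CC(=O)C(C=C=C(C)C)C(O)=C1C(=O)C[C@H](O[Si](C)(C)C(C)(C)C)c1ccccc1 | intermediate
10 | (S)-3-[(tert-butyldimethylsilyl)oxy]-1-[2,4-dihydroxy-6-methoxy-3-(3-methylbuta-1,2-dien-1-yl)phenyl]-3-phenylpropan-1-one (ortho-allenyl phenol) | COc1cc(O)c(C=C=C(C)C)c(O)c1C(=O)C[C@H](O[Si](C)(C)C(C)(C)C)c1ccccc1 | intermediate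
11 | (3S)-3-[(tert-butyldimethylsilyl)oxy]-1-[(3Z)-2-hydroxy-6-methoxy-3-(3-methylbut-2-en-1-ylidene)-4-oxocyclohexa-1,5-dien-1-yl]-3-phenylpropan-1-one (ortho-quinone methide) | COC1=CC(=O)/C(=C\C=C(C)C)C(O)=C1C(=O)C[C@H](O[Si](C)(C)C(C)(C)C)c1ccccc1 | intermediate
12 | (S)-3-[(tert-butyldimethylsilyl)oxy]-1-(5-hydroxy-7-methoxy-2,2-dimethyl-2H-chromen-6-yl)-3-phenylpropan-1-one | COc1cc2c(c(O)c1C(=O)C[C@H](O[Si](C)(C)C(C)(C)C)c1ccccc1)C=CC(C)(C)O2 | intermediate
13 | (S)-3-hydroxy-1-(5-hydroxy-7-methoxy-2,2-dimethyl-2H-chromen-6-yl)-3-phenylpropan-1-one | COc1cc2c(c(O)c1C(=O)C[C@H](O)c1ccccc1)C=CC(C)(C)O2 | target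

**Step count**
Total steps: 7. Longest linear sequence: 7 steps (1 → 13).

**Steps most likely to fail**

Step 6 (key step). The propargyl unit may migrate to the wrong ortho carbon (C5′), or the β-silyloxy ketone may lose silanol on prolonged heating. The fallback closes the pyran before the side chain exists; it sets out from 3 and rejoins the route at 13. The same thermal cascade on the simple acetophenone 3 (o-xylene, 140 °C) should give 1-(5-hydroxy-7-methoxy-2,2-dimethyl-2H-chromen-6-yl)ethan-1-one F1, from which any ring-fusion isomer can be removed on a robust compound. Benzoylation (BzCl, pyridine, DMAP) then gives 6-acetyl-7-methoxy-2,2-dimethyl-2H-chromen-5-yl benzoate F2. Baker–Venkataraman rearrangement (KOH, pyridine, 50 °C) gives 1-(5-hydroxy-7-methoxy-2,2-dimethyl-2H-chromen-6-yl)-3-phenylpropane-1,3-dione F3. Transfer hydrogenation with RuCl[(S,S)-TsDPEN](p-cymene) and HCO2H/Et3N should reduce the benzoyl carbonyl and give 13 directly, with no silyl group.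

Step 4. The reduction may stall because the diketone rests as its enol or cyclic hemiketal, the terminal alkyne may deactivate the ruthenium hydride, or facial selectivity may be insufficient. The fallback sets the stereocentre by asymmetric epoxidation instead of ketone reduction; it sets out from 3 and rejoins at 7. Protection of the chelated phenol (NaH, MOMCl, DMF) gives 1-[2-methoxy-6-(methoxymethoxy)-4-(2-methylbut-3-yn-2-yloxy)phenyl]ethan-1-one F4. Claisen–Schmidt condensation with benzaldehyde (KOH, EtOH) gives (E)-1-[2-methoxy-6-(methoxymethoxy)-4-(2-methylbut-3-yn-2-yloxy)phenyl]-3-phenylprop-2-en-1-one F5. Juliá–Colonna epoxidation (poly-D-leucine, urea–H2O2, DBU, THF) should give [2-methoxy-6-(methoxymethoxy)-4-(2-methylbut-3-yn-2-yloxy)phenyl][(2S,3R)-3-phenyloxiran-2-yl]methanone F6. Reductive cleavage of the Cα–O bond with SmI2 (THF/MeOH, −90 °C) leaves the Cβ–O bond intact and should give (S)-3-hydroxy-1-[2-methoxy-6-(methoxymethoxy)-4-(2-methylbut-3-yn-2-yloxy)phenyl]-3-phenylpropan-1-one F7. Removal of the MOM group next to the carbonyl (dilute HCl, MeOH, rt) then gives 7.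

Step 7. Cleavage of the hindered benzylic silyl ether may be slow, and forcing it may cause loss of the β-oxygen to the chalcone followed by ring closure of the phenol onto the enone. The fallback uses a silyl group that comes off under mild protic conditions; it sets out from 7 and rejoins at 13. Silylation with TESCl and imidazole in DMF gives (S)-1-[2-hydroxy-6-methoxy-4-(2-methylbut-3-yn-2-yloxy)phenyl]-3-phenyl-3-[(triethylsilyl)oxy]propan-1-one F8. The thermal cascade of step 6 (o-xylene, 140 °C) gives (S)-1-(5-hydroxy-7-methoxy-2,2-dimethyl-2H-chromen-6-yl)-3-phenyl-3-[(triethylsilyl)oxy]propan-1-one F9. Solvolysis with PPTS in MeOH at 0 °C should then release 13 without fluoride.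

**Further compounds**
F1 | step 6 | 1-(5-hydroxy-7-methoxy-2,2-dimethyl-2H-chromen-6-yl)ethan-1-one | COc1cc2c(c(O)c1C(C)=O)C=CC(C)(C)O2
F2 | step 6 | 6-acetyl-7-methoxy-2,2-dimethyl-2H-chromen-5-yl benzoate | COc1cc2c(c(OC(=O)c3ccccc3)c1C(C)=O)C=CC(C)(C)O2
F3 | step 6 | 1-(5-hydroxy-7-methoxy-2,2-dimethyl-2H-chromen-6-yl)-3-phenylpropane-1,3-dione | COc1cc2c(c(O)c1C(=O)CC(=O)c1ccccc1)C=CC(C)(C)O2
F4 | step 4 | 1-[2-methoxy-6-(methoxymethoxy)-4-(2-methylbut-3-yn-2-yloxy)phenyl]ethan-1-one | CC(=O)c1c(OCOC)cc(OC(C)(C)C#C)cc1OC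
F5 | step 4 | (E)-1-[2-methoxy-6-(methoxymethoxy)-4-(2-methylbut-3-yn-2-yloxy)phenyl]-3-phenylprop-2-en-1-one | COCOc1cc(OC(C)(C)C#C)cc(OC)c1C(=O)/C=C/c1ccccc1
F6 | step 4 | [2-methoxy-6-(methoxymethoxy)-4-(2-methylbut-3-yn-2-yloxy)phenyl][(2S,3R)-3-phenyloxiran-2-yl]methanone | COCOc1cc(OC(C)(C)C#C)cc(OC)c1C(=O)[C@@H]1[C@H](O1)c1ccccc1
F7 | step 4 | (S)-3-hydroxy-1-[2-methoxy-6-(methoxymethoxy)-4-(2-methylbut-3-yn-2-yloxy)phenyl]-3-phenylpropan-1-one | COCOc1cc(OC(C)(C)C#C)cc(OC)c1C(=O)C[C@H](O)c1ccccc1
F8 | step 7 | (S)-1-[2-hydroxy-6-methoxy-4-(2-methylbut-3-yn-2-yloxy)phenyl]-3-phenyl-3-[(triethylsilyl)oxy]propan-1-one | COc1cc(OC(C)(C)C#C)cc(O)c1C(=O)C[C@H](O[Si](CC)(CC)CC)c1ccccc1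
F9 | step 7 | (S)-1-(5-hydroxy-7-methoxy-2,2-dimethyl-2H-chromen-6-yl)-3-phenyl-3-[(triethylsilyl)oxy]propan-1-one | COc1cc2c(c(O)c1C(=O)C[C@H](O[Si](CC)(CC)CC)c1ccccc1)C=CC(C)(C)O2
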